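**Retrosynthetic overview**
1. Hidden ring: the O–CH2 carbon, the ring CH that carries it, the quaternary ring carbon with its methyl and the three carbons of the propanoic acid are the seven carbons of 3-methylcyclohexanone (ring B), cut between C=O and the α′-CH2. Both side chains therefore come from late oxidative opening of ring B, and the aryl ether from a Mitsunobu reaction with umbelliferone.
2. With the O–CH2 carbon as the ketone of ring B, the ring CH is an enol silane carbon. Ring A (the cyclohexene) is closed by gold-catalysed 6-endo-dig attack of this carbon on the methyl-bearing carbon of a propynyl group, which gives the C(CH3)=CH alkene in place and a cis ring fusion.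
3. The enol silane comes from copper-catalysed asymmetric conjugate addition of a chiral Grignard reagent to 3-methylcyclohex-2-enone (quaternary centre) with silyl trapping. The CH–isopropenyl centre comes from copper-catalysed SN2′ alkynylation of a prenol-derived allylic phosphate with propyne.
4. Ring order: ring B is bought, ring A is formed in the key step, ring B is opened afterwards; the coumarin rings are bought as umbelliferone.

Key step: step 7

Assumption: both antipodes of the chiral ligands of steps 4 and 6 are accessible, and each step is run with the antipode that gives the configuration drawn.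

Step 1
Reactants: 1 3-methylbut-2-en-1-ol (prenol)
Product: 2 tert-butyl(dimethyl)[(3-methylbut-2-en-1-yl)oxy]silane
Conditions: TBSCl, imidazole, DMF, 23 °C
Reagents that add atoms: tert-butyldimethylsilyl chloride, CC(C)(C)[Si](C)(C)Cl
Why: Silylation of a primary alcohol; the silyl ether should survive the allylic oxidation and the organoaluminium step and is later exchanged directly for bromide.

Step 2
Reactants: 2 tert-butyl(dimethyl)[(3-methylbut-2-en-1-yl)oxy]silane
Product: 3 (2E)-4-{[tert-butyl(dimethyl)silyl]oxy}-2-methylbut-2-en-1-ol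
Conditions: SeO2 (0.5 equiv), t-BuOOH, salicylic acid (cat.), CH2Cl2, 23 °C
Reagents that add atoms: tert-butyl hydroperoxide, CC(C)(C)OO
Why: Selenium dioxide allylic oxidation (ene reaction, then [2,3]-sigmatropic shift) should hydroxylate the methyl group trans to the chain, which fixes the E geometry needed for the SN2′ step.

Step 3
Reactants: 3 (2E)-4-{[tert-butyl(dimethyl)silyl]oxy}-2-methylbut-2-en-1-ol
Product: 4 (2E)-4-{[tert-butyl(dimethyl)silyl]oxy}-2-methylbut-2-en-1-yl diethyl phosphate
Conditions: ClP(O)(OEt)2, Et3N, DMAP (cat.), CH2Cl2, 0 °C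
Reagents that add atoms: diethyl chlorophosphate, CCOP(=O)(Cl)OCC
Why: O-Phosphorylation of the allylic alcohol installs the leaving group for copper-catalysed allylic substitution.

Step 4
Reactants: 4 (2E)-4-{[tert-butyl(dimethyl)silyl]oxy}-2-methylbut-2-en-1-yl diethyl phosphate; 5 propyne
Product: 7 tert-butyl(dimethyl){[(2R)-2-(prop-1-en-2-yl)pent-3-yn-1-yl]oxy}silane, via diisobutyl(prop-1-ynyl)aluminium 6 (not isolated)
Conditions: 5, i-Bu2AlH, Et3N (5 mol %), hexane, 0 → 23 °C; then 4, CuCl2·2H2O (5 mol %), chiral sulfonate-bearing imidazolinium salt (5.5 mol %), THF, −15 °C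
Reagents that add atoms: none
Why: Copper–NHC-catalysed enantioselective SN2′ allylic substitution of an E-allylic phosphate by an alkynylaluminium reagent: the propynyl group should add at the γ-carbon anti to the leaving phosphate, the ligand antipode selecting the alkene face so that the new stereocentre is R, while the double bond shifts to form the isopropenyl group.

Step 5
Reactants: 7 tert-butyl(dimethyl){[(2R)-2-(prop-1-en-2-yl)pent-3-yn-1-yl]oxy}silane
Product: 8 (4R)-5-bromo-4-(prop-1-en-2-yl)pent-2-yne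
Conditions: Ph3PBr2, CH2Cl2, 0 → 23 °C
Reagents that add atoms: triphenylphosphine dibromide, BrP(Br)(c1ccccc1)(c1ccccc1)c1ccccc1
Why: Direct conversion of a primary silyl ether into the bromide (Appel-type substitution at CH2); the stereocentre is not involved.

Step 6
Reactants: 8 (4R)-5-bromo-4-(prop-1-en-2-yl)pent-2-yne; 9 3-methylcyclohex-2-en-1-one
Product: 12 tert-butyl(dimethyl)({(3R)-3-methyl-3-[(2R)-2-(prop-1-en-2-yl)pent-3-yn-1-yl]cyclohex-1-en-1-yl}oxy)silane, via Grignard reagent 10 (not isolated), via magnesium enolate 11 (not isolated)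
Conditions: Mg, Et2O, 35 °C; then 9, Cu(OTf)2 (3 mol %), chiral C2-symmetric imidazolinium chloride (4 mol %), Et2O, 0 °C; then TBSOTf, Et3N, −78 → 0 °C
Reagents that add atoms: tert-butyldimethylsilyl trifluoromethanesulfonate, CC(C)(C)[Si](C)(C)OS(=O)(=O)C(F)(F)F
Why: Copper–NHC-catalysed asymmetric conjugate addition of a Grignard reagent to a β-methyl cyclohexenone should build the quaternary centre (3R by catalyst control; the side-chain centre is not epimerizable), and O-silylation of the magnesium enolate fixes the enol double bond towards C2, the carbon that must become the nucleophile.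

Step 7
Reactants: 12 tert-butyl(dimethyl)({(3R)-3-methyl-3-[(2R)-2-(prop-1-en-2-yl)pent-3-yn-1-yl]cyclohex-1-en-1-yl}oxy)silane
Product: 13 (4aR,6S,8aR)-4a,8-dimethyl-6-(prop-1-en-2-yl)-3,4,4a,5,6,8a-hexahydronaphthalen-1(2H)-one (cis-fused)
Conditions: [(tBuXPhos)Au(NCMe)]SbF6 (5 mol %; tBuXPhos = 2-di-tert-butylphosphino-2′,4′,6′-triisopropylbiphenyl), CH2Cl2/MeOH (10:1), 23 °C
Reagents that add atoms: none
Why: The cationic gold complex binds the alkyne and the enol silane carbon (C2 of 12, C8a of 13) adds anti to gold at the distal, methyl-bearing alkyne carbon; the silyloxocarbenium ion then gives its silyl group to methanol and the vinylgold is protonated, so the ketone and the trisubstituted ring alkene form without base. The closest known reaction type is the gold-catalysed 6-endo-dig carbocyclization of cyclic silyl enol ethers onto tethered alkynes to give fused carbocycles. Ring A is closed in the 6-endo-dig mode. The new stereocentre C8a is controlled by the neighbouring quaternary carbon C4a: the alkyne is tethered to C4a and can reach only the enol ether face on its own side, so the ring fusion should be cis (H-8a cis to the 4a-methyl), and because C–C bond formation is the last event at this carbon, no protonation step decides its configuration. The step needs 6-endo over 5-exo attack and C- over O-attack: the methyl cap makes the distal alkyne carbon the less hindered one, the branched propargylic carbon shields the proximal one and the bulky biarylphosphine adds to this bias, while the soft enol silane carbon secures C-attack. The isopropenyl group cannot reach the activated alkyne in a ring of useful size and should stay untouched.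

Step 8
Reactants: 13 (4aR,6S,8aR)-4a,8-dimethyl-6-(prop-1-en-2-yl)-3,4,4a,5,6,8a-hexahydronaphthalen-1(2H)-one
Product: 15 (4aR,6S,8aR)-2-hydroxy-4a,8-dimethyl-6-(prop-1-en-2-yl)-3,4,4a,5,6,8a-hexahydronaphthalen-1(2H)-one (both C2 epimers), via potassium enolate 14 (not isolated)
Conditions: KN(SiMe3)2, THF, −78 °C; then 2-(phenylsulfonyl)-3-phenyloxaziridine, −78 °C; AcOH
Reagents that add atoms: 2-(phenylsulfonyl)-3-phenyloxaziridine, O=S(=O)(c1ccccc1)N1OC1c1ccccc1
Why: Kinetic deprotonation by the bulky amide at the unhindered C2 methylene rather than at the hindered ring-fusion CH, followed by electrophilic enolate hydroxylation with an N-sulfonyloxaziridine, should give the α′-ketol; the new carbinol centre is destroyed in step 9 and the cis ring fusion is expected to be the more stable one.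

Step 9
Reactants: 15 (4aR,6S,8aR)-2-hydroxy-4a,8-dimethyl-6-(prop-1-en-2-yl)-3,4,4a,5,6,8a-hexahydronaphthalen-1(2H)-one
Product: 17 methyl (1R,4S,6R)-6-(3,3-dimethoxypropyl)-2,6-dimethyl-4-(prop-1-en-2-yl)cyclohex-2-ene-1-carboxylate, via aldehyde ester 16 (not isolated)
Conditions: Pb(OAc)4, MeOH/toluene, 0 °C; then HC(OMe)3, PPTS, 23 °C
Reagents that add atoms: methanol, CO; trimethyl orthoformate, COC(OC)OC
Why: α-Ketol (glycol-type) cleavage with Pb(OAc)4 in methanol should give the methyl ester from the ketone carbon and the aldehyde from the carbinol carbon, so ring B opens with its two termini already differentiated; the aldehyde is masked in the same flask as its dimethyl acetal.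

Step 10
Reactants: 17 methyl (1R,4S,6R)-6-(3,3-dimethoxypropyl)-2,6-dimethyl-4-(prop-1-en-2-yl)cyclohex-2-ene-1-carboxylate
Product: 18 [(1R,4S,6R)-6-(3,3-dimethoxypropyl)-2,6-dimethyl-4-(prop-1-en-2-yl)cyclohex-2-en-1-yl]methanol
Conditions: i-Bu2AlH, CH2Cl2, −78 → 0 °C
Reagents that add atoms: none
Why: Hydride reduction of the ester to the primary alcohol; acetal and alkenes are inert and the adjacent stereocentre is not enolized under these conditions.

Step 11
Reactants: 18 [(1R,4S,6R)-6-(3,3-dimethoxypropyl)-2,6-dimethyl-4-(prop-1-en-2-yl)cyclohex-2-en-1-yl]methanol; 19 7-hydroxy-2H-chromen-2-one (umbelliferone)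
Product: 20 7-{[(1R,4S,6R)-6-(3,3-dimethoxypropyl)-2,6-dimethyl-4-(prop-1-en-2-yl)cyclohex-2-en-1-yl]methoxy}-2H-chromen-2-one
Conditions: PPh3, DIAD, THF, 0 → 23 °C
Reagents that add atoms: none
Why: Mitsunobu etherification of a primary alcohol with an acidic phenol; the reacting carbon is a CH2, so no stereocentre is touched.

Step 12
Reactants: 20 7-{[(1R,4S,6R)-6-(3,3-dimethoxypropyl)-2,6-dimethyl-4-(prop-1-en-2-yl)cyclohex-2-en-1-yl]methoxy}-2H-chromen-2-one
Product: 21 3-[(1R,2R,5S)-1,3-dimethyl-2-{[(2-oxo-2H-chromen-7-yl)oxy]methyl}-5-(prop-1-en-2-yl)cyclohex-3-en-1-yl]propanal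
Conditions: AcOH/THF/H2O (3:1:1), 40 °C
Reagents that add atoms: water, O
Why: Mild acid-catalysed acetal hydrolysis should free the aldehyde without touching the aryl ether, the lactone or the alkenes.

Step 13
Reactants: 21 3-[(1R,2R,5S)-1,3-dimethyl-2-{[(2-oxo-2H-chromen-7-yl)oxy]methyl}-5-(prop-1-en-2-yl)cyclohex-3-en-1-yl]propanal
Product: 22 3-[(1R,2R,5S)-1,3-dimethyl-2-{[(2-oxo-2H-chromen-7-yl)oxy]methyl}-5-(prop-1-en-2-yl)cyclohex-3-en-1-yl]propanoic acid (target)
Conditions: NaClO2, NaH2PO4, 2-methylbut-2-ene, t-BuOH/H2O, 0 → 23 °C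
Reagents that add atoms: sodium chlorite, [Na+].[O-]Cl=O
Why: Pinnick oxidation of the aldehyde to the acid; the hypochlorite scavenger protects the alkenes and the near-neutral buffer leaves the coumarin lactone closed.

**Compound list**
1 | 3-methylbut-2-en-1-ol | CC(C)=CCO | starting material
2 | tert-butyl(dimethyl)[(3-methylbut-2-en-1-yl)oxy]silane | CC(C)=CCO[Si](C)(C)C(C)(C)C | intermediate
3 | (2E)-4-{[tert-butyl(dimethyl)silyl]oxy}-2-methylbut-2-en-1-ol | OC/C(C)=C/CO[Si](C)(C)C(C)(C)C | intermediate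
4 | (2E)-4-{[tert-butyl(dimethyl)silyl]oxy}-2-methylbut-2-en-1-yl diethyl phosphate | CCOP(=O)(OCC)OC/C(C)=C/CO[Si](C)(C)C(C)(C)C | intermediate
5 | propyne | CC#C | starting material
6 | diisobutyl(prop-1-ynyl)aluminium | CC#C[Al](CC(C)C)CC(C)C | intermediate
7 | tert-butyl(dimethyl){[(2R)-2-(prop-1-en-2-yl)pent-3-yn-1-yl]oxy}silane | CC#C[C@H](CO[Si](C)(C)C(C)(C)C)C(C)=C | intermediate
8 | (4R)-5-bromo-4-(prop-1-en-2-yl)pent-2-yne | CC#C[C@H](CBr)C(C)=C | intermediate
9 | 3-methylcyclohex-2-en-1-one | CC1=CC(=O)CCC1 | starting material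
10 | bromo[(2R)-2-(prop-1-en-2-yl)pent-3-yn-1-yl]magnesium | CC#C[C@H](C[Mg]Br)C(C)=C | intermediate
11 | bromomagnesium (3R)-3-methyl-3-[(2R)-2-(prop-1-en-2-yl)pent-3-yn-1-yl]cyclohex-1-en-1-olate | CC#C[C@H](C[C@@]1(C)CCCC(O[Mg]Br)=C1)C(C)=C | intermediate
12 | tert-butyl(dimethyl)({(3R)-3-methyl-3-[(2R)-2-(prop-1-en-2-yl)pent-3-yn-1-yl]cyclohex-1-en-1-yl}oxy)silane | CC#C[C@H](C[C@@]1(C)CCCC(O[Si](C)(C)C(C)(C)C)=C1)C(C)=C | intermediate
13 | (4aR,6S,8aR)-4a,8-dimethyl-6-(prop-1-en-2-yl)-3,4,4a,5,6,8a-hexahydronaphthalen-1(2H)-one | C=C(C)[C@@H]1C=C(C)[C@@H]2C(=O)CCC[C@]2(C)C1 | intermediate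
14 | potassium (4aR,6S,8aR)-4a,8-dimethyl-6-(prop-1-en-2-yl)-3,4,4a,5,6,8a-hexahydronaphthalen-1-olate | C=C(C)[C@@H]1C=C(C)[C@@H]2C(O[K])=CCC[C@]2(C)C1 | intermediate
15 | (4aR,6S,8aR)-2-hydroxy-4a,8-dimethyl-6-(prop-1-en-2-yl)-3,4,4a,5,6,8a-hexahydronaphthalen-1(2H)-one (C2 epimers) | C=C(C)[C@@H]1C=C(C)[C@@H]2C(=O)C(O)CC[C@]2(C)C1 | intermediate
16 | methyl (1R,4S,6R)-2,6-dimethyl-6-(3-oxopropyl)-4-(prop-1-en-2-yl)cyclohex-2-ene-1-carboxylate | C=C(C)[C@@H]1C=C(C)[C@H](C(=O)OC)[C@](C)(CCC=O)C1 | intermediate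
17 | methyl (1R,4S,6R)-6-(3,3-dimethoxypropyl)-2,6-dimethyl-4-(prop-1-en-2-yl)cyclohex-2-ene-1-carboxylate | C=C(C)[C@@H]1C=C(C)[C@H](C(=O)OC)[C@](C)(CCC(OC)OC)C1 | intermediate
18 | [(1R,4S,6R)-6-(3,3-dimethoxypropyl)-2,6-dimethyl-4-(prop-1-en-2-yl)cyclohex-2-en-1-yl]methanol | C=C(C)[C@@H]1C=C(C)[C@H](CO)[C@](C)(CCC(OC)OC)C1 | intermediate
19 | 7-hydroxy-2H-chromen-2-one (umbelliferone) | O=c1ccc2ccc(O)cc2o1 | starting material
20 | 7-{[(1R,4S,6R)-6-(3,3-dimethoxypropyl)-2,6-dimethyl-4-(prop-1-en-2-yl)cyclohex-2-en-1-yl]methoxy}-2H-chromen-2-one | C=C(C)[C@@H]1C=C(C)[C@H](COc2ccc3ccc(=O)oc3c2)[C@](C)(CCC(OC)OC)C1 | intermediate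
21 | 3-[(1R,2R,5S)-1,3-dimethyl-2-{[(2-oxo-2H-chromen-7-yl)oxy]methyl}-5-(prop-1-en-2-yl)cyclohex-3-en-1-yl]propanal | C=C(C)[C@@H]1C=C(C)[C@H](COc2ccc3ccc(=O)oc3c2)[C@](C)(CCC=O)C1 | intermediate
22 | 3-[(1R,2R,5S)-1,3-dimethyl-2-{[(2-oxo-2H-chromen-7-yl)oxy]methyl}-5-(prop-1-en-2-yl)cyclohex-3-en-1-yl]propanoic acid | C=C(C)[C@@H]1C=C(C)[C@H](COc2ccc3ccc(=O)oc3c2)[C@](C)(CCC(=O)O)C1 | target

**Step count:** 13 steps in total. **Longest linear sequence:** 13 steps (1 → 22); propyne 5, enone 9 and umbelliferone 19 enter without steps of their own.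

**Steps most likely to fail, with fallbacks**

Step 7. The risk is that the enol silane attacks the proximal alkyne carbon (5-exo-dig closure, wrong ring size), or that the enol silane is protodesilylated before the ring closes. The fallback sets out from 12 and replaces π-acid catalysis by a cross-coupling in which the carbon–iodine bond fixes the site of bond formation. The enol silane is cleaved (TBAF, AcOH, THF) to (3R)-3-methyl-3-[(2R)-2-(prop-1-en-2-yl)pent-3-yn-1-yl]cyclohexan-1-one F1. Ruthenium-catalysed trans-hydrosilylation ([Cp*Ru(NCMe)3]PF6, Et3SiH, CH2Cl2, 0 °C) should place silicon on the methyl-bearing alkyne carbon, cis to the side chain, and give (3R)-3-methyl-3-[(2S,3Z)-2-(prop-1-en-2-yl)-4-(triethylsilyl)pent-3-en-1-yl]cyclohexan-1-one F2. Iododesilylation with retention (N-iodosuccinimide, hexafluoroisopropanol, 0 °C) gives (3R)-3-[(2S,3Z)-4-iodo-2-(prop-1-en-2-yl)pent-3-en-1-yl]-3-methylcyclohexan-1-one F3. Palladium-catalysed intramolecular α-alkenylation of the ketone enolate (Pd(PPh3)4, KOt-Bu, THF, 23 °C) then forms the same ring bond; the ring-fusion centre can equilibrate under the basic conditions to the cis isomer, and the route is re-joined at 13.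

Step 4. The risk is incomplete SN2′ site selectivity and erosion of enantioselectivity, because the 2-methyl group of the allylic phosphate crowds the copper–allyl intermediate. The fallback sets out from 3 and sets the same stereocentre by epoxide chemistry. Sharpless asymmetric epoxidation (Ti(OiPr)4, L-(+)-diethyl tartrate, t-BuOOH, 4 Å molecular sieves, CH2Cl2, −20 °C) should give [(2S,3S)-3-({[tert-butyl(dimethyl)silyl]oxy}methyl)-2-methyloxiran-2-yl]methanol F4. Diethyl(prop-1-ynyl)aluminium (from 5, n-BuLi and Et2AlCl; toluene, 0 °C) opens the epoxide at C3 with inversion to (2R,3R)-3-({[tert-butyl(dimethyl)silyl]oxy}methyl)-2-methylhex-4-yne-1,2-diol F5. 1,1′-Thiocarbonyldiimidazole (THF, 60 °C) gives (4R)-4-[(2R)-1-{[tert-butyl(dimethyl)silyl]oxy}pent-3-yn-2-yl]-4-methyl-1,3-dioxolane-2-thione F6. Corey–Winter olefination (P(OMe)3, 110 °C) turns the 1,2-diol unit into the isopropenyl group and the route is re-joined at 7.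

Step 8. The risk is deprotonation at the more acidic ring-fusion CH instead of the C2 methylene, which would misplace the oxidation and let the β,γ-double bond slide into conjugation. The fallback sets out from 13 and takes its regiocontrol from enamine formation, which avoids the substituted α-carbon because of allylic strain. Pyrrolidine with TiCl4 (toluene, 0 → 23 °C) should give 1-[(4aR,6S,8aR)-4a,8-dimethyl-6-(prop-1-en-2-yl)-3,4,4a,5,6,8a-hexahydronaphthalen-1-yl]pyrrolidine F7. Oxidation with dibenzoyl peroxide (THF, 0 °C) and aqueous work-up gives (4aR,6S,8aR)-4a,8-dimethyl-1-oxo-6-(prop-1-en-2-yl)-1,2,3,4,4a,5,6,8a-octahydronaphthalen-2-yl benzoate F8 (C2 epimers). Methanolysis (K2CO3, MeOH, 0 °C) re-joins the route at 15.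

**Further compounds**
F1 | step 7 | (3R)-3-methyl-3-[(2R)-2-(prop-1-en-2-yl)pent-3-yn-1-yl]cyclohexan-1-one | CC#C[C@H](C[C@@]1(C)CCCC(=O)C1)C(C)=C
F2 | step 7 | (3R)-3-methyl-3-[(2S,3Z)-2-(prop-1-en-2-yl)-4-(triethylsilyl)pent-3-en-1-yl]cyclohexan-1-one | C=C(C)[C@@H](C[C@@]1(C)CCCC(=O)C1)/C=C(/C)[Si](CC)(CC)CC
F3 | step 7 | (3R)-3-[(2S,3Z)-4-iodo-2-(prop-1-en-2-yl)pent-3-en-1-yl]-3-methylcyclohexan-1-one | C=C(C)[C@@H](C[C@@]1(C)CCCC(=O)C1)/C=C(/C)I
F4 | step 4 | [(2S,3S)-3-({[tert-butyl(dimethyl)silyl]oxy}methyl)-2-methyloxiran-2-yl]methanol | OC[C@]1(C)O[C@H]1CO[Si](C)(C)C(C)(C)C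
F5 | step 4 | (2R,3R)-3-({[tert-butyl(dimethyl)silyl]oxy}methyl)-2-methylhex-4-yne-1,2-diol | CC#C[C@H](CO[Si](C)(C)C(C)(C)C)[C@@](C)(O)CO
F6 | step 4 | (4R)-4-[(2R)-1-{[tert-butyl(dimethyl)silyl]oxy}pent-3-yn-2-yl]-4-methyl-1,3-dioxolane-2-thione | CC#C[C@H](CO[Si](C)(C)C(C)(C)C)[C@]1(C)COC(=S)O1
F7 | step 8 | 1-[(4aR,6S,8aR)-4a,8-dimethyl-6-(prop-1-en-2-yl)-3,4,4a,5,6,8a-hexahydronaphthalen-1-yl]pyrrolidine | C=C(C)[C@@H]1C=C(C)[C@@H]2C(N3CCCC3)=CCC[C@]2(C)C1
F8 | step 8 | (4aR,6S,8aR)-4a,8-dimethyl-1-oxo-6-(prop-1-en-2-yl)-1,2,3,4,4a,5,6,8a-octahydronaphthalen-2-yl benzoate | C=C(C)[C@@H]1C=C(C)[C@@H]2C(=O)C(OC(=O)c3ccccc3)CC[C@]2(C)C1
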